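**Plan**

- Retrosynthesis, first cut: the bond between the ketone carbon and C5 of the chromene. It is made from a C5 aryllithium and 2,4,6-trimethoxybenzaldehyde, followed by oxidation.
- Second cut, both bonds together: the aryl ether bond O1–C8a and the double bond C3=C4 of the pyran ring. This leaves a 2-fluorobenzaldehyde (C4 is the formyl carbon, C8a carries fluorine) and a tertiary alcohol that already holds O1–C2–C3. C3 carries a temporary formyl group, masked as a dimethyl acetal, which is removed later by decarbonylation.
- Enabling feature: C4 sits on C4a, ortho to C8a in the benzene ring (ring A). As CHO it activates C8a–F for ipso substitution by the alkoxide and is then the electrophile that C3 attacks. The six-membered ring O1–C2–C3–C4–C4a–C8a (ring B) therefore closes with the ring fusion fixed by the position of the fluorine.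
- Forward order: ring A is purchased; ring B is built in step 3; the helper CHO is removed in step 4; the trimethoxyphenyl ring (ring C) is joined in step 5; oxidation and one BCl3 step then free both phenols.
- Stereochemistry: the target has no stereocentre. The C3=C4 bond is cis by the ring. The carbinol of step 5 is racemic and is oxidized in step 6.

Key step: step 3

Assumption: 3-bromo-5-fluorophenol, 4,4-dimethoxy-2-methylbutan-2-ol and 2,4,6-trimethoxybenzaldehyde are taken as purchasable.

**Route**

Step 1
Reactants: 1 3-bromo-5-fluorophenol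
Product: 2 1-(benzyloxy)-3-bromo-5-fluorobenzene
Conditions: BnBr, K2CO3, DMF, rt
Reagents that add atoms: benzyl bromide, BrCc1ccccc1
Why: Williamson ether synthesis of the phenoxide; the benzyl ether should survive amide bases, alkoxides, RhCl(PPh3)3 and n-BuLi and is cleaved by BCl3 at the end.

Step 2
Reactants: 2 1-(benzyloxy)-3-bromo-5-fluorobenzene
Product: 4 4-(benzyloxy)-2-bromo-6-fluorobenzaldehyde, via aryllithium 3 (not isolated)
Conditions: LiN(iPr)2, THF, -78 °C; DMF, -78 to -40 °C; then H2O
Reagents that add atoms: N,N-dimethylformamide, CN(C)C=O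
Why: Acidity-controlled ortho-lithiation at the C–H flanked by fluorine and bromine (the amide base does not exchange bromine), followed by formylation of the aryllithium with DMF.

Step 3
Reactants: 4 4-(benzyloxy)-2-bromo-6-fluorobenzaldehyde; 5 4,4-dimethoxy-2-methylbutan-2-ol
Product: 9 7-(benzyloxy)-5-bromo-2,2-dimethyl-2H-chromene-3-carbaldehyde, via sodium alkoxide 6 (not isolated), via aryl ether acetal 7 (not isolated), via dialdehyde 8 (not isolated)
Conditions: 5 (1.3 equiv), NaH (1.2 equiv), DMF, 0 °C; 4, 0 °C to rt; then 1 M aq HCl, THF, rt; then NaOAc, pyrrolidine (0.3 equiv), 50 °C (one flask)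
Reagents that add atoms: water, O
Why: The tertiary alkoxide 6 adds at the C–F carbon ortho to the formyl group and fluoride leaves (addition–elimination SNAr through a Meisenheimer adduct), which forms O1–C8a; fluoride should be displaced far faster than the bromide on the other ortho carbon. Aqueous acid then unmasks the dimethyl acetal, and the pyrrolidine enamine of the new aliphatic aldehyde attacks the neighbouring aryl aldehyde and eliminates to the conjugated enal, an intramolecular aldol condensation that forms C3=C4. The closest known reaction types are the SNAr of tert-butoxide with fluorobenzaldehydes and the aldol half of the salicylaldehyde–enal oxa-Michael/aldol chromene annulation, whose aryloxy aldehyde intermediate is of the same kind as 8. Ring B closes in a 6-(enolexo)-exo-trig mode; no stereocentre is formed and the double bond is cis by the ring. The step needs site selectivity for C8a and for C3, and the substrate secures both: it has one C–F bond and one CH2 next to a carbonyl group. Should 8 lose the phenoxide by retro-oxa-Michael reaction, re-addition and aldol condensation should lead to the same product.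

Step 4
Reactants: 9 7-(benzyloxy)-5-bromo-2,2-dimethyl-2H-chromene-3-carbaldehyde
Product: 10 7-(benzyloxy)-5-bromo-2,2-dimethyl-2H-chromene
Conditions: RhCl(PPh3)3 (1.1 equiv), toluene, 110 °C
Reagents that add atoms: none
Why: Tsuji–Wilkinson decarbonylation: the formyl C–H adds to monovalent rhodium, CO is extruded and reductive elimination leaves H on C3 with the ring double bond in place, while the aryl bromide should stay inert.

Step 5
Reactants: 10 7-(benzyloxy)-5-bromo-2,2-dimethyl-2H-chromene; 11 2,4,6-trimethoxybenzaldehyde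
Product: 13 rac-[7-(benzyloxy)-2,2-dimethyl-2H-chromen-5-yl](2,4,6-trimethoxyphenyl)methanol, via chromenyllithium 12 (not isolated)
Conditions: n-BuLi, THF, -78 °C; 11, -78 to 0 °C; then H2O
Reagents that add atoms: none
Why: Bromine–lithium exchange at -78 °C followed by 1,2-addition of the aryllithium to a non-enolizable aldehyde; the new carbinol centre is racemic and is removed in step 6.

Step 6
Reactants: 13 rac-[7-(benzyloxy)-2,2-dimethyl-2H-chromen-5-yl](2,4,6-trimethoxyphenyl)methanol
Product: 14 [7-(benzyloxy)-2,2-dimethyl-2H-chromen-5-yl](2,4,6-trimethoxyphenyl)methanone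
Conditions: Dess–Martin periodinane, pyridine, CH2Cl2, 0 °C to rt
Reagents that add atoms: none
Why: Dess–Martin oxidation of a doubly benzylic secondary alcohol under buffered conditions, which should leave the acid-sensitive carbinol un-ionized and the chromene double bond untouched.

Step 7
Reactants: 14 [7-(benzyloxy)-2,2-dimethyl-2H-chromen-5-yl](2,4,6-trimethoxyphenyl)methanone
Product: 16 (2-hydroxy-4,6-dimethoxyphenyl)(7-hydroxy-2,2-dimethyl-2H-chromen-5-yl)methanone, via boron aryloxide 15 (not isolated)
Conditions: BCl3, C6HMe5, CH2Cl2, -78 °C, then 0 °C; MeOH/H2O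
Reagents that add atoms: none
Why: BCl3 with pentamethylbenzene as cation scavenger cleaves the aryl benzyl ether at -78 °C, and on warming the ketone-chelated boron removes one of the two equivalent ortho methoxy groups (chelation-controlled demethylation); the boron chelate so formed should resist a second cleavage.

**Compound list**

1 | 3-bromo-5-fluorophenol | Oc1cc(F)cc(Br)c1 | starting material
2 | 1-(benzyloxy)-3-bromo-5-fluorobenzene | Fc1cc(Br)cc(OCc2ccccc2)c1 | intermediate
3 | [4-(benzyloxy)-2-bromo-6-fluorophenyl]lithium | [Li]c1c(F)cc(OCc2ccccc2)cc1Br | intermediate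
4 | 4-(benzyloxy)-2-bromo-6-fluorobenzaldehyde | O=Cc1c(F)cc(OCc2ccccc2)cc1Br | intermediate
5 | 4,4-dimethoxy-2-methylbutan-2-ol | COC(OC)CC(C)(C)O | starting material
6 | sodium 4,4-dimethoxy-2-methylbutan-2-olate | COC(OC)CC(C)(C)[O-].[Na+] | intermediate
7 | 4-(benzyloxy)-2-bromo-6-[(4,4-dimethoxy-2-methylbutan-2-yl)oxy]benzaldehyde | COC(OC)CC(C)(C)Oc1cc(OCc2ccccc2)cc(Br)c1C=O | intermediate
8 | 4-(benzyloxy)-2-bromo-6-[(2-methyl-4-oxobutan-2-yl)oxy]benzaldehyde | O=CCC(C)(C)Oc1cc(OCc2ccccc2)cc(Br)c1C=O | intermediate
9 | 7-(benzyloxy)-5-bromo-2,2-dimethyl-2H-chromene-3-carbaldehyde | O=CC1=Cc2c(Br)cc(OCc3ccccc3)cc2OC1(C)C | intermediate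
10 | 7-(benzyloxy)-5-bromo-2,2-dimethyl-2H-chromene | CC1(C)C=Cc2c(Br)cc(OCc3ccccc3)cc2O1 | intermediate
11 | 2,4,6-trimethoxybenzaldehyde | COc1cc(OC)c(C=O)c(OC)c1 | starting material
12 | [7-(benzyloxy)-2,2-dimethyl-2H-chromen-5-yl]lithium | [Li]c1cc(OCc2ccccc2)cc2c1C=CC(C)(C)O2 | intermediate
13 | rac-[7-(benzyloxy)-2,2-dimethyl-2H-chromen-5-yl](2,4,6-trimethoxyphenyl)methanol (racemic) | COc1cc(OC)c(C(O)c2cc(OCc3ccccc3)cc3c2C=CC(C)(C)O3)c(OC)c1 | intermediate
14 | [7-(benzyloxy)-2,2-dimethyl-2H-chromen-5-yl](2,4,6-trimethoxyphenyl)methanone | COc1cc(OC)c(C(=O)c2cc(OCc3ccccc3)cc3c2C=CC(C)(C)O3)c(OC)c1 | intermediate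
15 | {7-[(dichloroboranyl)oxy]-2,2-dimethyl-2H-chromen-5-yl}(2,4,6-trimethoxyphenyl)methanone | COc1cc(OC)c(C(=O)c2cc(OB(Cl)Cl)cc3c2C=CC(C)(C)O3)c(OC)c1 | intermediate
16 | (2-hydroxy-4,6-dimethoxyphenyl)(7-hydroxy-2,2-dimethyl-2H-chromen-5-yl)methanone | COc1cc(O)c(C(=O)c2cc(O)cc3c2C=CC(C)(C)O3)c(OC)c1 | target

**Count and risks**

Total step count: 7. Longest linear sequence: 7 steps (1 to 16).

Step 3. What may go wrong: the hindered tertiary alkoxide may substitute too slowly at a fluoride that is activated only by a formyl group whose pull is weakened by the para benzyloxy group. The alkoxide may instead add to the aldehyde, or the tertiary aryl ether may ionize in the acid stage. The fallback sets out from 4 and makes the aryl–oxygen bond first with a small oxygen nucleophile. Compound 4 is treated with the sodium alkoxide of 2-(methanesulfonyl)ethanol (NaH, DMF) to give 4-(benzyloxy)-2-bromo-6-[2-(methanesulfonyl)ethoxy]benzaldehyde F1, which loses ethenyl methyl sulfone under the basic conditions to give 4-(benzyloxy)-2-bromo-6-hydroxybenzaldehyde F2. F2 is then condensed with 3-methylbut-2-enal (K2CO3, 1,4-dioxane, reflux) in the known oxa-Michael/aldol chromene annulation. The fallback comes back to the route at 9.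

Step 4. What may go wrong: CO extrusion from the hindered alkenoyl rhodium hydride may stall, or RhCl(PPh3)3 may insert into the C–Br bond at the temperature needed. The fallback sets out from 4 and avoids the formyl helper altogether. SNAr of 4 with the sodium alkoxide of 2-methylbut-3-en-2-ol (NaH, DMF) should give 4-(benzyloxy)-2-bromo-6-[(2-methylbut-3-en-2-yl)oxy]benzaldehyde F3. Wittig methylenation (Ph3PCH3Br, KOt-Bu, THF, 0 °C) should give 5-(benzyloxy)-1-bromo-2-ethenyl-3-[(2-methylbut-3-en-2-yl)oxy]benzene F4. Ring-closing metathesis with the second-generation Grubbs catalyst (CH2Cl2, 40 °C) then closes ring B with loss of ethene. The fallback comes back to the route at 10.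

Step 7. What may go wrong: while the mixture is warmed for the demethylation, the second ortho methoxy group may also be cleaved, or HCl may add to or oligomerize the electron-rich chromene double bond. The fallback sets out from 10 and moves the hidden phenol of ring C from a methyl ether to a benzyl ether, so that the last step is a debenzylation at -78 °C only. 2-Hydroxy-4,6-dimethoxybenzaldehyde (purchased) is benzylated (BnBr, K2CO3, DMF) to 2-(benzyloxy)-4,6-dimethoxybenzaldehyde F5. Compound 10 is lithiated as in step 5 and added to F5 to give racemic [7-(benzyloxy)-2,2-dimethyl-2H-chromen-5-yl][2-(benzyloxy)-4,6-dimethoxyphenyl]methanol F6. Dess–Martin oxidation gives [7-(benzyloxy)-2,2-dimethyl-2H-chromen-5-yl][2-(benzyloxy)-4,6-dimethoxyphenyl]methanone F7. BCl3 with C6HMe5 at -78 °C should remove both benzyl groups and leave the methyl ethers. The fallback comes back to the route at 16.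

**Further compounds**

F1 | step 3 | 4-(benzyloxy)-2-bromo-6-[2-(methanesulfonyl)ethoxy]benzaldehyde | CS(=O)(=O)CCOc1cc(OCc2ccccc2)cc(Br)c1C=O
F2 | step 3 | 4-(benzyloxy)-2-bromo-6-hydroxybenzaldehyde | O=Cc1c(O)cc(OCc2ccccc2)cc1Br
F3 | step 4 | 4-(benzyloxy)-2-bromo-6-[(2-methylbut-3-en-2-yl)oxy]benzaldehyde | C=CC(C)(C)Oc1cc(OCc2ccccc2)cc(Br)c1C=O
F4 | step 4 | 5-(benzyloxy)-1-bromo-2-ethenyl-3-[(2-methylbut-3-en-2-yl)oxy]benzene | C=CC(C)(C)Oc1cc(OCc2ccccc2)cc(Br)c1C=C
F5 | step 7 | 2-(benzyloxy)-4,6-dimethoxybenzaldehyde | COc1cc(OC)c(C=O)c(OCc2ccccc2)c1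
F6 | step 7 | rac-[7-(benzyloxy)-2,2-dimethyl-2H-chromen-5-yl][2-(benzyloxy)-4,6-dimethoxyphenyl]methanol (racemic) | COc1cc(OC)c(C(O)c2cc(OCc3ccccc3)cc3c2C=CC(C)(C)O3)c(OCc2ccccc2)c1
F7 | step 7 | [7-(benzyloxy)-2,2-dimethyl-2H-chromen-5-yl][2-(benzyloxy)-4,6-dimethoxyphenyl]methanone | COc1cc(OC)c(C(=O)c2cc(OCc3ccccc3)cc3c2C=CC(C)(C)O3)c(OCc2ccccc2)c1
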